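## Retrosynthetic overview

1. Ajugaciliatin A ⇐ 1β,12-diol chlorohydrin by double esterification with (S)-2-methylbutanoic acid; the chlorohydrin comes from a 4α,18-epoxide with HCl; the butenolide and C12 carbinol come from a C12 aldehyde and 4-bromofuranone (Ni/Cr coupling).
2. C12 aldehyde ⇐ 9β-allyl trans-decalone by global hydride reduction, 4,18-epoxide formation, 6,19-diacetylation and ozonolysis.
3. Key step: the trans-decalone ⇐ a monocyclic ring-A iodomethyl ketone by a radical cascade. An α-keto radical closes ring B 6-endo (C7–C8), and the resulting tertiary C9 radical is allylated (C9–C11).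
4. Ring A ⇐ a bicyclic lactone from an organocatalytic Diels–Alder reaction of 3-hydroxy-2-pyrone with the Knoevenagel adduct of methyl acetoacetate and tiglaldehyde. This sets C1, C4, C5 and C10 and brings in O1, O4 and C18.
5. Ring order: ring A (step 2) → ring B (step 7) → butenolide appended (step 12).

Assumption: intermediates are described with clerodane numbering (C1–C20); β is the face of H-10, α the face of C19/C20. The cinchona catalyst (step 2) and the Cr ligand (step 12) are used as the pseudo-enantiomer/antipode that gives the configurations drawn.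

## Route

**Step 1**
Reactants: 1 methyl acetoacetate; 2 (E)-2-methylbut-2-enal (tiglaldehyde)
Product: 3 methyl (2Z,4E)-2-acetyl-4-methylhexa-2,4-dienoate
Conditions: TiCl4, pyridine, THF, 0 °C → rt
Reagents that add atoms: none
Why: Knoevenagel condensation (Lehnert conditions); alkylidene acetoacetates form mainly as the Z isomer (alkenyl cis to CO2Me), and any E isomer or its 2H-pyran valence tautomer can re-equilibrate under the amine catalysis of step 2.

**Step 2**
Reactants: 3; 4 3-hydroxy-2H-pyran-2-one
Product: 5 methyl (1R,4R,5S,6R)-5-acetyl-6-[(2E)-but-2-en-2-yl]-4-hydroxy-3-oxo-2-oxabicyclo[2.2.2]oct-7-ene-5-carboxylate (lactone bridge O1–C18 on the β-face; acetyl exo, CO2Me and butenyl endo)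
Conditions: 6′-OH cinchona bifunctional catalyst (10 mol %), EtOAc, 0 °C → rt
Reagents that add atoms: none
Why: Base-catalysed asymmetric Diels–Alder reaction of a 3-hydroxy-2-pyrone; the dienolate γ-carbon bonds to the β-carbon (C10) and the carbinol carbon to the doubly activated α-carbon (C5), the ketone-exo transition state places CO2Me and butenyl endo, and the hydrogen-bonding catalyst fixes the absolute sense, so C1, C4, C5 and C10 are set in one step.

**Step 3**
Reactants: 5
Product: 6 methyl (1R,4R,5S,6R)-5-acetyl-6-[(2E)-but-2-en-2-yl]-4-hydroxy-3-oxo-2-oxabicyclo[2.2.2]octane-5-carboxylate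
Conditions: H2 (1 atm), RhCl(PPh3)3 (5 mol %), PhH, rt
Reagents that add atoms: none
Why: Homogeneous hydrogenation with Wilkinson's catalyst reduces the strained cis-disubstituted bicyclic alkene and leaves the hindered trisubstituted butenyl alkene; neutral conditions avoid retro-aldol of the β-hydroxy dicarbonyl, and no stereocentre is created.

**Step 4**
Reactants: 6
Product: 7 dimethyl (1R,2S,3R,4R)-2-acetyl-3-[(2E)-but-2-en-2-yl]-1,4-dihydroxycyclohexane-1,2-dicarboxylate (C1 β-OH; C4 α-OH, β-CO2Me; C5 α-CO2Me, β-acetyl; C10 α-butenyl)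
Conditions: p-TsOH (cat.), MeOH, 40 °C
Reagents that add atoms: methanol, CO
Why: Acid-catalysed methanolysis (transesterification) of the strained boat-locked δ-lactone; acid rather than base avoids retro-aldol cleavage of C4–C5, and ring A relaxes to the chair with O1, butenyl and acetyl equatorial and both CO2Me groups axial.

**Step 5**
Reactants: 7
Product: 8 the 1-O-TBS ether of 7 (C4 tertiary OH free)
Conditions: TBSCl, imidazole, DMF, rt
Reagents that add atoms: tert-butyldimethylsilyl chloride, CC(C)(C)[Si](C)(C)Cl
Why: Selective silylation of the secondary alcohol; the tertiary α-hydroxy ester OH does not react with TBSCl/imidazole.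

**Step 6**
Reactants: 8
Product: 9 dimethyl (1R,2S,3R,4R)-3-[(2E)-but-2-en-2-yl]-4-(TBSO)-2-(2-iodoacetyl)-1-(TMSO)cyclohexane-1,2-dicarboxylate
Conditions: TMSOTf, Et3N, CH2Cl2, 0 °C; then NIS, THF, −78 → 0 °C
Reagents that add atoms: trimethylsilyl triflate, C[Si](C)(C)OS(=O)(=O)C(F)(F)F; N-iodosuccinimide, O=C1CCC(=O)N1I
Why: The acetyl CH3 is the only enolisable position (C5 is quaternary), so silyl enol ether formation followed by electrophilic iodination gives the iodomethyl ketone regiospecifically, and the tertiary OH is capped as its TMS ether in the same operation.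

**Step 7 (key step)**
Reactants: 9; 10 allyl ethyl sulfone
Product: 11 trans-decalone (H-10β): C1 β-OTBS; C4 α-OTMS, β-CO2Me; C5 α-CO2Me; C6 ketone; C8 α-Me; C9 α-Me, β-allyl
Conditions: 10 (5 equiv), AIBN (portionwise), PhCl/heptane, reflux, 0.05 M
Reagents that add atoms: none (the allyl group comes from 10)
Why: Proposed new method: ethyl radical (from EtSO2• losing SO2) abstracts iodine to give the electrophilic α-keto radical at C7, which cyclises 6-endo onto the electron-rich trisubstituted alkene through a chair transition state (trans ring fusion follows from the trans-diequatorial acyl/butenyl groups on ring A; the E alkene places the C8 methyl equatorial), and the nucleophilic tertiary C9 radical then adds to the electron-poor allyl sulfone on the equatorial β-face, anti to the 1,3-diaxial C5 CO2Me, and expels EtSO2• to carry the chain; the closest known reactions are 6-endo cyclisations of α-iodoketone radicals and tin-free radical allylation of iodides with allyl sulfones.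

**Step 8**
Reactants: 11
Product: 12 tetraol: C4 α-OH, β-CH2OH; C5 α-CH2OH; C6 α-OH; C1 β-OTBS; C9 β-allyl
Conditions: LiAlH4, THF, 0 °C → rt; then K2CO3, MeOH
Reagents that add atoms: none
Why: Hydride reduction of the ketone and both methyl esters; hydride adds to C6 axially from the β-face (only axial H at C8 and C10, whereas the α-face is blocked by the adjacent axial C19 group) to give the equatorial 6α-alcohol, and methanolysis removes the tertiary TMS ether while the TBS ether stays.

**Step 9**
Reactants: 12
Product: 13 4α,18-epoxide (spiro-oxirane, O α, CH2 β) with free 6α-OH and 19-OH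
Conditions: PPh3, DIAD, THF, 0 °C → rt
Reagents that add atoms: none
Why: Mitsunobu-type cyclodehydration of the 1,2-diol; the primary C18 oxyphosphonium is displaced by the neighbouring tertiary O4 (3-exo-tet, retention at C4), whereas the 1,3-diol units only form reversible phosphoranes (oxetane closure is slow) and the trans-diaxial C18/C19 arms cannot form a tetrahydrofuran.

**Step 10**
Reactants: 13
Product: 14 6α,19-diacetate of 13
Conditions: Ac2O, pyridine, DMAP (cat.), rt
Reagents that add atoms: acetic anhydride, CC(=O)OC(C)=O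
Why: Standard acetylation of the only free hydroxyls (primary C19 and secondary C6); the epoxide and TBS ether are inert.

**Step 11**
Reactants: 14
Product: 15 C12 aldehyde (C9 β-CH2CHO)
Conditions: O3, CH2Cl2/MeOH, −78 °C; then PPh3
Reagents that add atoms: ozone, [O-][O+]=O
Why: Ozonolysis of the only alkene with reductive work-up; epoxide, acetates and silyl ether survive.

**Step 12**
Reactants: 15; 16 4-bromofuran-2(5H)-one
Product: 17 (12S)-12-hydroxy butenolide (C12 bonded to C4 of the furanone), otherwise as 15
Conditions: CrCl2, NiCl2 (cat.), chiral sulfonamide ligand, Et3N, THF/MeCN, rt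
Reagents that add atoms: none
Why: Nozaki–Hiyama–Kishi coupling of the β-bromo-butenolide with the aldehyde (tolerates esters, lactone and epoxide); the chiral sulfonamide ligand on chromium controls the new C12 carbinol (reagent control, 12S).

**Step 13**
Reactants: 17
Product: 18 1β,4α,12S-triol 18-chloride 6α,19-diacetate
Conditions: conc. aq. HCl, THF, 0 °C → rt
Reagents that add atoms: hydrogen chloride, Cl
Why: Chloride opens the protonated spiro-epoxide at the primary C18 by SN2 (C4 keeps its 4α-OH), and the same acid cleaves the TBS ether; acetates and the butenolide tolerate aqueous HCl at rt.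

**Step 14**
Reactants: 18; 19 (S)-2-methylbutanoic acid
Product: 20 ajugaciliatin A
Conditions: 19 (4 equiv), EDC·HCl, DMAP, CH2Cl2, 0 °C → rt
Reagents that add atoms: none
Why: Steglich esterification acylates the two secondary hydroxyls (O1 and O12) while the tertiary C4–OH is inert and the chlorohydrin is stable to DMAP; the acid's stereocentre is carried in unchanged.

## Compound list

1 | methyl acetoacetate | COC(=O)CC(C)=O | starting material
2 | (E)-2-methylbut-2-enal | C/C=C(\C)C=O | starting material
3 | methyl (2Z,4E)-2-acetyl-4-methylhexa-2,4-dienoate | COC(=O)/C(C(C)=O)=C\C(C)=C\C | intermediate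
4 | 3-hydroxy-2H-pyran-2-one | O=C1OC=CC=C1O | starting material
5 | methyl (1R,4R,5S,6R)-5-acetyl-6-[(2E)-but-2-en-2-yl]-4-hydroxy-3-oxo-2-oxabicyclo[2.2.2]oct-7-ene-5-carboxylate | CC(=O)[C@]1(C(=O)OC)[C@@H](/C(C)=C/C)[C@H]2C=C[C@]1(O)C(=O)O2 | intermediate
6 | 7,8-dihydro-5 (saturated bicyclic lactone) | CC(=O)[C@]1(C(=O)OC)[C@@H](/C(C)=C/C)[C@H]2CC[C@]1(O)C(=O)O2 | intermediate
7 | dimethyl (1R,2S,3R,4R)-2-acetyl-3-[(2E)-but-2-en-2-yl]-1,4-dihydroxycyclohexane-1,2-dicarboxylate | CC(=O)[C@]1(C(=O)OC)[C@@H](/C(C)=C/C)[C@H](O)CC[C@]1(O)C(=O)OC | intermediate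
8 | 4-O-TBS ether of 7 (cyclohexane numbering; clerodane O1) | CC(=O)[C@]1(C(=O)OC)[C@@H](/C(C)=C/C)[C@H](O[Si](C)(C)C(C)(C)C)CC[C@]1(O)C(=O)OC | intermediate
9 | iodomethyl ketone, C4–OTMS, O1–TBS | ICC(=O)[C@]1(C(=O)OC)[C@@H](/C(C)=C/C)[C@H](O[Si](C)(C)C(C)(C)C)CC[C@]1(O[Si](C)(C)C)C(=O)OC | intermediate
10 | allyl ethyl sulfone | C=CCS(=O)(=O)CC | starting material
11 | 9β-allyl trans-decal-6-one 4β,5α-diester (1β-OTBS, 4α-OTMS, 8α-Me, 9α-Me) | C=CC[C@@]1(C)[C@H](C)CC(=O)[C@]2(C(=O)OC)[C@@H]1[C@H](O[Si](C)(C)C(C)(C)C)CC[C@]2(O[Si](C)(C)C)C(=O)OC | intermediate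
12 | 4α,6α,18,19-tetraol (1β-OTBS, 9β-allyl) | C=CC[C@@]1(C)[C@H](C)C[C@H](O)[C@]2(CO)[C@@H]1[C@H](O[Si](C)(C)C(C)(C)C)CC[C@]2(O)CO | intermediate
13 | 4α,18-epoxide 6α,19-diol | C=CC[C@@]1(C)[C@H](C)C[C@H](O)[C@]2(CO)[C@@H]1[C@H](O[Si](C)(C)C(C)(C)C)CC[C@]23CO3 | intermediate
14 | 4α,18-epoxide 6α,19-diacetate | C=CC[C@@]1(C)[C@H](C)C[C@H](OC(C)=O)[C@]2(COC(C)=O)[C@@H]1[C@H](O[Si](C)(C)C(C)(C)C)CC[C@]23CO3 | intermediate
15 | C12 aldehyde | O=CC[C@@]1(C)[C@H](C)C[C@H](OC(C)=O)[C@]2(COC(C)=O)[C@@H]1[C@H](O[Si](C)(C)C(C)(C)C)CC[C@]23CO3 | intermediate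
16 | 4-bromofuran-2(5H)-one | BrC1=CC(=O)OC1 | starting material
17 | (12S)-12-hydroxy butenolide, 1β-OTBS, 4α,18-epoxide, 6α,19-diacetate | O[C@@H](C[C@@]1(C)[C@H](C)C[C@H](OC(C)=O)[C@]2(COC(C)=O)[C@@H]1[C@H](O[Si](C)(C)C(C)(C)C)CC[C@]23CO3)C1=CC(=O)OC1 | intermediate
18 | 1β,4α,12S-triol 18-chloride 6α,19-diacetate | O[C@@H](C[C@@]1(C)[C@H](C)C[C@H](OC(C)=O)[C@]2(COC(C)=O)[C@@H]1[C@H](O)CC[C@]2(O)CCl)C1=CC(=O)OC1 | intermediate
19 | (S)-2-methylbutanoic acid | CC[C@H](C)C(=O)O | starting material
20 | ajugaciliatin A | CC[C@H](C)C(=O)O[C@@H](C[C@@]1(C)[C@H](C)C[C@H](OC(C)=O)[C@]2(COC(C)=O)[C@@H]1[C@H](OC(=O)[C@@H](C)CC)CC[C@]2(O)CCl)C1=CC(=O)OC1 | target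

## Summary

Total steps: 14. Longest linear sequence: 14 (steps 1–14; 4, 10, 16 and 19 enter as purchased materials).

Steps most likely to fail, with fallbacks:

1. **Step 7 (radical cascade).** Risks are premature trapping of the C7 radical, loss of the tertiary C9 iodide/radical by elimination, and imperfect β-face selectivity at C9 because of the peri C1 oxygen. Fallback: deliver the two-carbon unit intramolecularly. Replace the O1 silyl ether by a vinyl(diphenyl)silyl ether so that, after the same 6-endo closure, the C9 radical is captured 7-endo on the tethered vinylsilane (Bu3SnH). Tamao oxidation and oxidation of the C12 alcohol then give the aldehyde with C11 necessarily β.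

2. **Step 2 (pyrone Diels–Alder).** Risks are a wrong exo/endo or C5 outcome through a stepwise Michael–aldol path, retro-aldol, or re-aromatisation to a 6-alkylated hydroxypyrone. Fallback: switch from the anionic organocatalytic mode to a concerted Lewis-acid cycloaddition. Use 3-(TBSO)-2-pyrone with geometrically pure (Z)-3 under a chiral Cu(II)–bis(oxazoline) catalyst (two-point binding to the β-keto ester) or high pressure, and remove the silyl group afterwards.

3. **Step 12 (C12 configuration in the Ni/Cr coupling).** Risk is low or reversed diastereoselectivity on this remote, neopentyl aldehyde. Fallback: run the coupling without ligand, oxidise the C12 epimer mixture to the ketone (Dess–Martin) and set 12S by CBS reduction.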